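The ten-membered carbocycle (C1–C10) is made one atom too large: in thiacycle dioxide 22 sulfur bridges C1 and C10, the carbon that carries the C14 methyl ester. A Ramberg–Bäcklund reaction (chlorination at C10, episulfone, loss of SO2) excises sulfur and in the same operation creates the ring-cis C1=C10 acrylate, the feature the contraction exploits. The thiacycle is assembled from a Z-enal (C1–C6), a proline-aldol-derived propargylic mesylate (C7–C9, C11, C13) and a thioglycolate (S, C10, C14) by an anti-selective allenylindium addition (C6–C7) and a macrocyclic S-alkylation. Alkyne carbonylation to the lactone, two acylations and a hydroxyl-directed epoxidation complete the target.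

Key step: step 15

Remark on numbering: germacranolide numbering is used (ring C1–C10; C11–C13 lactone carbons; C14 ester carbon on C10; C15 methyl on C4).
Remark on stereochemistry: the target as written has a cis-4,5-epoxide (C3 and C6 on the same side), so a Z-C4=C5 alkene is carried. C10 is an epimer mixture from step 9 to step 14 and becomes sp2 in step 15. The Pd/In propargylation of step 12 is taken to run with net inversion at the propargylic carbon.

Step 1
Reactants: 1 but-2-yn-1-ol
Product: 2 (Z)-3-iodobut-2-en-1-ol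
Conditions: Red-Al, THF, 0 °C; then I2, −78 → 0 °C
Reagents that add atoms: iodine, II
Why: Hydroxyl-directed trans-hydroalumination places aluminium on C3 cis to CH2OH, and iodinolysis with retention should give the Z-vinyl iodide that fixes the later Z-C4=C5 geometry.

Step 2
Reactants: 2 (Z)-3-iodobut-2-en-1-ol
Product: 3 (Z)-triethyl[(3-iodobut-2-en-1-yl)oxy]silane
Conditions: TESCl, imidazole, CH2Cl2, 0 °C
Reagents that add atoms: chlorotriethylsilane, CC[Si](Cl)(CC)CC
Why: Standard silylation; the primary triethylsilyl ether is chosen because step 6 can oxidise it directly to the aldehyde.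

Step 3
Reactants: 3 (Z)-triethyl[(3-iodobut-2-en-1-yl)oxy]silane; 4 3-chloro-N-methoxy-N-methylpropanamide
Product: 5 (4Z)-1-chloro-4-methyl-6-(triethylsilyloxy)hex-4-en-3-one
Conditions: 3, t-BuLi (2.1 equiv), Et2O, −78 °C; MgBr2·OEt2; then 4, −78 → 0 °C
Reagents that add atoms: none
Why: Iodine–lithium exchange with retention of alkene geometry, transmetalation to magnesium to suppress enolisation, and acylation by the Weinreb amide (the chelate stops at the ketone) should join C3 to C4.

Step 4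
Reactants: 5 (4Z)-1-chloro-4-methyl-6-(triethylsilyloxy)hex-4-en-3-one
Product: 6 (3R,4Z)-1-chloro-4-methyl-6-(triethylsilyloxy)hex-4-en-3-ol
Conditions: (S)-Me-CBS (20 mol %), BH3·SMe2, THF, −30 °C; MeOH quench
Reagents that add atoms: none
Why: Corey–Bakshi–Shibata reduction with the α-branched alkenyl group as the large substituent should give the (R)-allylic alcohol (C3) by 1,2-hydride delivery.

Step 5
Reactants: 6 (3R,4Z)-1-chloro-4-methyl-6-(triethylsilyloxy)hex-4-en-3-ol
Product: 7 (3R,4Z)-3-(tert-butyldimethylsilyloxy)-1-chloro-4-methyl-6-(triethylsilyloxy)hex-4-ene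
Conditions: TBSOTf, 2,6-lutidine, CH2Cl2, −78 °C
Reagents that add atoms: tert-butyldimethylsilyl triflate, CC(C)(C)[Si](C)(C)OS(=O)(=O)C(F)(F)F
Why: Silylation with the triflate protects C3–OH with the group that is meant to survive to step 24.

Step 6
Reactants: 7 (3R,4Z)-3-(tert-butyldimethylsilyloxy)-1-chloro-4-methyl-6-(triethylsilyloxy)hex-4-ene
Product: 8 (2Z,4R)-4-(tert-butyldimethylsilyloxy)-6-chloro-3-methylhex-2-enal
Conditions: (COCl)2, DMSO, CH2Cl2, −78 → −30 °C; then Et3N, −78 °C
Reagents that add atoms: none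
Why: Swern conditions oxidise a primary triethylsilyl ether directly to the aldehyde while the secondary TBS ether stays, which should give the Z-enal (CHO = C6) without a free allylic alcohol.

Step 7
Reactants: 9 methyl sulfanylacetate (methyl thioglycolate); 10 4-methoxytrityl chloride
Product: 11 methyl [(4-methoxytrityl)sulfanyl]acetate
Conditions: Et3N, CH2Cl2, 0 °C → rt
Reagents that add atoms: none
Why: S-Tritylation of the thiol; the acid-labile Mmt group masks sulfur through the enolate and palladium steps.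

Step 8
Reactants: 12 [(4-methoxybenzyl)oxy]acetaldehyde; 13 3-(trimethylsilyl)prop-2-ynal
Product: 14 (2S,3S)-3-hydroxy-2-[(4-methoxybenzyl)oxy]-5-(trimethylsilyl)pent-4-ynal
Conditions: L-proline (20 mol %), DMF, 4 °C, slow addition of 12 to 13 (3 equiv)
Reagents that add atoms: none
Why: Proline-catalysed direct cross-aldol (enamine catalysis) with the α-alkoxy aldehyde as donor and the non-enolisable ynal as acceptor should give the anti (2S,3S) adduct through the Houk–List transition state, setting C8 and the C7 carbinol that later leaves with inversion.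

Step 9
Reactants: 14 (2S,3S)-3-hydroxy-2-[(4-methoxybenzyl)oxy]-5-(trimethylsilyl)pent-4-ynal; 11 methyl [(4-methoxytrityl)sulfanyl]acetate
Product: 16 methyl (3S,4S,5S)-3,5-dihydroxy-4-[(4-methoxybenzyl)oxy]-2-[(4-methoxytrityl)sulfanyl]hept-6-ynoate (C2 epimers), via silylalkyne diol 15 (not isolated)
Conditions: 11 (2.6 equiv), LDA, THF, −78 °C; then 14; then K2CO3, MeOH, 0 °C
Reagents that add atoms: none
Why: Lithium ester-enolate aldol addition under Felkin–Anh (polar) control by the α-OPMB group should give the 3,4-anti carbinol (C9), C10 forms as a mixture that step 15 erases, and carbonate in methanol then removes the alkynyl silane.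

Step 10
Reactants: 16 methyl (3S,4S,5S)-3,5-dihydroxy-4-[(4-methoxybenzyl)oxy]-2-[(4-methoxytrityl)sulfanyl]hept-6-ynoate
Product: 17 methyl (3S,4R,5S)-3-hydroxy-4-[(4-methoxybenzyl)oxy]-5-(methylsulfonyloxy)-2-[(4-methoxytrityl)sulfanyl]hept-6-ynoate
Conditions: MsCl (1.1 equiv), Et3N, CH2Cl2, −40 °C
Reagents that add atoms: methanesulfonyl chloride, CS(Cl)(=O)=O
Why: Site-selective sulfonylation: the propargylic hydroxyl should react, while the other is shielded by the neighbouring Mmt-thio carbon and hydrogen-bonded to the ester.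

Step 11
Reactants: 17 methyl (3S,4R,5S)-3-hydroxy-4-[(4-methoxybenzyl)oxy]-5-(methylsulfonyloxy)-2-[(4-methoxytrityl)sulfanyl]hept-6-ynoate
Product: 18 methyl (3S,4R,5S)-4-[(4-methoxybenzyl)oxy]-5-(methylsulfonyloxy)-2-[(4-methoxytrityl)sulfanyl]-3-(triethylsilyloxy)hept-6-ynoate
Conditions: TESOTf, 2,6-lutidine, CH2Cl2, −78 °C
Reagents that add atoms: triethylsilyl triflate, CC[Si](CC)(CC)OS(=O)(=O)C(F)(F)F
Why: Silylation with the triflate protects the β-hydroxy ester (C9–OH) against retro-aldol cleavage in the later base steps.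

Step 12
Reactants: 8 (2Z,4R)-4-(tert-butyldimethylsilyloxy)-6-chloro-3-methylhex-2-enal; 18 methyl (3S,4R,5S)-4-[(4-methoxybenzyl)oxy]-5-(methylsulfonyloxy)-2-[(4-methoxytrityl)sulfanyl]-3-(triethylsilyloxy)hept-6-ynoate
Product: 19 seco chloride (C1-Cl; 3-OTBS; 4Z; 6-OH; 7-ethynyl; 8-OPMB; 9-OTES; 10-SMmt; C14 methyl ester)
Conditions: Pd(dppf)Cl2 (5 mol %), InI (1.5 equiv), THF–HMPA 3:1, rt
Reagents that add atoms: none
Why: Marshall–Tamaru umpolung propargylation: anti-SN2' oxidative addition of Pd(0), transmetalation to the allenylindium and 1,2-addition to the enal through a cyclic SE2' transition state should give the anti homopropargylic alcohol with net inversion at C7, so C6 and C7 are set by reagent control.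

Step 13
Reactants: 19 seco chloride
Product: 21 eleven-membered cyclic sulfide (S bridging C1/C10; 3-OTBS; 6-OH; 7-ethynyl; 8-OPMB; 9-OTES; 10-CO2Me), via seco thiol 20 (not isolated)
Conditions: TFA (1 %), Et3SiH, CH2Cl2, 0 °C; concentrate; then Cs2CO3, Bu4NI (cat.), DMF (2 mM), 40 °C
Reagents that add atoms: none
Why: Acidolysis of the S–Mmt bond (cation trapped by the silane) followed by high-dilution caesium thiolate SN2 macrocyclisation onto the primary chloride (iodide catalysis) should close the thiacycle.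

Step 14
Reactants: 21 eleven-membered cyclic sulfide
Product: 22 eleven-membered cyclic sulfone (S,S-dioxide of 21)
Conditions: Oxone, NaHCO3, THF–MeOH–H2O, 0 °C → rt
Reagents that add atoms: potassium peroxymonosulfate (Oxone), [K+].[O-]S(=O)(=O)OO
Why: Chemoselective sulfide-to-sulfone oxidation; buffered Oxone without a ketone should not epoxidise the alkenes or the allylic alcohol.

Step 15
Reactants: 22 eleven-membered cyclic sulfone
Product: 25 ten-membered (1(10)E,4Z)-diene methyl ester (3-OTBS; 6-OH; 7-ethynyl; 8-OPMB; 9-OTES), via 10-chloro sulfone 23 (not isolated), via episulfone 24 (not isolated)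
Conditions: LiHMDS (1.05 equiv), THF, −78 °C; NCS; then KOt-Bu (4 equiv), −78 → −20 °C
Reagents that add atoms: none
Why: The C10–H between sulfone and ester is removed selectively and chlorinated by NCS; KOt-Bu then deprotonates C1 (the only α-sulfonyl hydrogens left) and 1,3-displacement of chloride, directly or after chlorine transfer to C1, closes episulfone 24, which loses SO2 stereospecifically, so the 11-membered thiacycle contracts to the 10-membered carbocycle with the new C1=C10 bond. This is a Ramberg–Bäcklund ring contraction, the reaction type used to make cycloalkenes and medium-ring enediynes from the next larger thiacycle dioxide. The only ring that is closed is the three-membered episulfone (3-exo-tet); the carbocycle arises by extrusion and not by a medium-ring closure. No stereocentre is formed; the alkene geometry follows from the cis-fused episulfone, the fusion that a ring already holding the cis C4=C5 bond accommodates without trans-cycloalkene strain, which places C2 and C9 cis (1(10)E). The step needs carbanion chemistry confined to C10 and C1: the C9 silyloxy group is a poor leaving group at −78 °C, the C6 alkoxide and the acetylide only consume base, and no other C–H is acidified by the sulfone.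

Step 16
Reactants: 25 ten-membered diene methyl ester
Product: 26 6,12-lactone (α-methylene-γ-butyrolactone; 3-OTBS; 8-OPMB; 9-OTES)
Conditions: PdCl2 (10 mol %), PPh3, SnCl2, CO (8 bar), MeCN, 70 °C
Reagents that add atoms: carbon monoxide, [C-]#[O+]
Why: Palladium-catalysed cyclocarbonylation of a homopropargylic alcohol: the alkoxycarbonylpalladium from the only free hydroxyl (C6) adds across the alkyne (5-exo) and protonolysis should give the α-methylene lactone, trans-fused because C6 and C7 are already set.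

Step 17
Reactants: 26 6,12-lactone
Product: 27 C8 alcohol (3-OTBS; 9-OTES)
Conditions: DDQ, CH2Cl2–pH 7 buffer, 0 °C
Reagents that add atoms: none
Why: Oxidative cleavage of the PMB ether by DDQ (hydride abstraction and hydrolysis of the oxocarbenium ion) leaves silyl ethers, esters and the electron-poor alkenes untouched.

Step 18
Reactants: 28 methyl angelate [methyl (Z)-2-methylbut-2-enoate]
Product: 29 (Z)-2-methylbut-2-en-1-ol
Conditions: DIBAL-H, CH2Cl2, −78 °C
Reagents that add atoms: none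
Why: 1,2-Reduction of the ester with DIBAL-H keeps the Z alkene.

Step 19
Reactants: 29 (Z)-2-methylbut-2-en-1-ol
Product: 30 [(2R,3S)-2,3-dimethyloxiran-2-yl]methanol
Conditions: Ti(Oi-Pr)4, D-(−)-DET, t-BuOOH, 4 Å MS, CH2Cl2, −20 °C
Reagents that add atoms: tert-butyl hydroperoxide, CC(C)(C)OO
Why: Sharpless asymmetric epoxidation; the D-(−)-tartrate catalyst delivers oxygen to the face that gives the (2R,3S)-epoxy alcohol, setting both side-chain stereocentres.

Step 20
Reactants: 30 [(2R,3S)-2,3-dimethyloxiran-2-yl]methanol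
Product: 31 (2S,3S)-2,3-dimethyloxirane-2-carboxylic acid
Conditions: RuCl3 (cat.), NaIO4, CCl4–MeCN–H2O, rt
Reagents that add atoms: sodium periodate, [Na+].[O-]I(=O)(=O)=O
Why: Ruthenium tetroxide oxidation of the primary alcohol to the acid should leave the epoxide and its stereocentres untouched (the descriptor at C2 changes only by priority).

Step 21
Reactants: 27 C8 alcohol; 31 (2S,3S)-2,3-dimethyloxirane-2-carboxylic acid
Product: 32 8-O-[(2S,3S)-2,3-epoxy-2-methylbutanoyl] ester (3-OTBS; 9-OTES)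
Conditions: 31, 2,4,6-Cl3C6H2COCl, Et3N, toluene; then 27, DMAP, rt
Reagents that add atoms: none
Why: Yamaguchi esterification through the mixed anhydride acylates C8–OH; the acid has no α-hydrogen, so it cannot epimerise, and the hindered acyl group goes on first so that no acetyl migration can occur.

Step 22
Reactants: 32 8-O-epoxyangelate
Product: 33 C9 alcohol (3-OTBS)
Conditions: PPTS, MeOH–CH2Cl2, 0 °C → rt
Reagents that add atoms: none
Why: Mild acid methanolysis removes the triethylsilyl ether and should leave the hindered TBS ether and the ester-deactivated epoxide.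

Step 23
Reactants: 33 C9 alcohol
Product: 34 9-acetate (3-OTBS)
Conditions: Ac2O, pyridine, DMAP (cat.), CH2Cl2, 0 °C
Reagents that add atoms: acetic anhydride, CC(=O)OC(C)=O
Why: DMAP-catalysed acetylation of the only free hydroxyl.

Step 24
Reactants: 34 9-acetate
Product: 35 C3 alcohol (4Z-alkene precursor of the target)
Conditions: HF·pyridine, pyridine, THF, 0 °C → rt
Reagents that add atoms: none
Why: Pyridine-buffered fluoride desilylation frees C3–OH without opening the side-chain epoxide or adding to the methylene lactone.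

Step 25
Reactants: 35 C3 alcohol
Product: 36 target (CNP0301544.1)
Conditions: m-CPBA, NaHCO3, CH2Cl2, 0 °C
Reagents that add atoms: 3-chloroperoxybenzoic acid, O=C(OO)c1cccc(Cl)c1
Why: Hydroxyl-directed peracid epoxidation (Henbest): allylic 1,3-strain in the Z-allylic alcohol leads to the threo epoxy alcohol on the outer face that the ring leaves open, setting C4 and C5, while the electron-poor C1=C10 and C11=C13 alkenes should not react.

Compound list
1 | but-2-yn-1-ol | CC#CCO | starting material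
2 | (Z)-3-iodobut-2-en-1-ol | C/C(I)=C/CO | intermediate
3 | (Z)-triethyl[(3-iodobut-2-en-1-yl)oxy]silane | C/C(I)=C/CO[Si](CC)(CC)CC | intermediate
4 | 3-chloro-N-methoxy-N-methylpropanamide | ClCCC(=O)N(C)OC | starting material
5 | (4Z)-1-chloro-4-methyl-6-(triethylsilyloxy)hex-4-en-3-one | ClCCC(=O)/C(C)=C\CO[Si](CC)(CC)CC | intermediate
6 | (3R,4Z)-1-chloro-4-methyl-6-(triethylsilyloxy)hex-4-en-3-ol | ClCC[C@@H](O)/C(C)=C\CO[Si](CC)(CC)CC | intermediate
7 | (3R,4Z)-3-(tert-butyldimethylsilyloxy)-1-chloro-4-methyl-6-(triethylsilyloxy)hex-4-ene | ClCC[C@@H](O[Si](C)(C)C(C)(C)C)/C(C)=C\CO[Si](CC)(CC)CC | intermediate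
8 | (2Z,4R)-4-(tert-butyldimethylsilyloxy)-6-chloro-3-methylhex-2-enal (C1–C6; CHO = C6) | ClCC[C@@H](O[Si](C)(C)C(C)(C)C)/C(C)=C\C=O | intermediate
9 | methyl sulfanylacetate (methyl thioglycolate) | COC(=O)CS | starting material
10 | 4-methoxytrityl chloride | COc1ccc(C(Cl)(c2ccccc2)c2ccccc2)cc1 | starting material
11 | methyl [(4-methoxytrityl)sulfanyl]acetate | COC(=O)CSC(c1ccccc1)(c1ccccc1)c1ccc(OC)cc1 | intermediate
12 | [(4-methoxybenzyl)oxy]acetaldehyde | O=CCOCc1ccc(OC)cc1 | starting material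
13 | 3-(trimethylsilyl)prop-2-ynal | O=CC#C[Si](C)(C)C | starting material
14 | (2S,3S)-3-hydroxy-2-[(4-methoxybenzyl)oxy]-5-(trimethylsilyl)pent-4-ynal | O=C[C@@H](OCc1ccc(OC)cc1)[C@@H](O)C#C[Si](C)(C)C | intermediate
15 | methyl (3S,4S,5S)-3,5-dihydroxy-4-[(4-methoxybenzyl)oxy]-2-[(4-methoxytrityl)sulfanyl]-7-(trimethylsilyl)hept-6-ynoate (C2 epimers; not isolated) | C[Si](C)(C)C#C[C@H](O)[C@H](OCc1ccc(OC)cc1)[C@H](O)C(SC(c1ccccc1)(c1ccccc1)c1ccc(OC)cc1)C(=O)OC | intermediate
16 | methyl (3S,4S,5S)-3,5-dihydroxy-4-[(4-methoxybenzyl)oxy]-2-[(4-methoxytrityl)sulfanyl]hept-6-ynoate (C2 epimers) | C#C[C@H](O)[C@H](OCc1ccc(OC)cc1)[C@H](O)C(SC(c1ccccc1)(c1ccccc1)c1ccc(OC)cc1)C(=O)OC | intermediate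
17 | methyl (3S,4R,5S)-3-hydroxy-4-[(4-methoxybenzyl)oxy]-5-(methylsulfonyloxy)-2-[(4-methoxytrityl)sulfanyl]hept-6-ynoate (C2 epimers) | C#C[C@H](OS(C)(=O)=O)[C@H](OCc1ccc(OC)cc1)[C@H](O)C(SC(c1ccccc1)(c1ccccc1)c1ccc(OC)cc1)C(=O)OC | intermediate
18 | methyl (3S,4R,5S)-4-[(4-methoxybenzyl)oxy]-5-(methylsulfonyloxy)-2-[(4-methoxytrityl)sulfanyl]-3-(triethylsilyloxy)hept-6-ynoate (C2 epimers; C7–C10, C11, C13, C14) | C#C[C@H](OS(C)(=O)=O)[C@H](OCc1ccc(OC)cc1)[C@H](O[Si](CC)(CC)CC)C(SC(c1ccccc1)(c1ccccc1)c1ccc(OC)cc1)C(=O)OC | intermediate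
19 | seco chloride: open chain C1(Cl)–C2–C3(OTBS)–C4(Me)=C5(Z)–C6(OH)–C7(ethynyl)–C8(OPMB)–C9(OTES)–C10(SMmt)–CO2Me; C3, C6, C7, C8, C9 as in 36 | ClCC[C@@H](O[Si](C)(C)C(C)(C)C)/C(C)=C\[C@@H](O)[C@H](C#C)[C@H](OCc1ccc(OC)cc1)[C@H](O[Si](CC)(CC)CC)C(SC(c1ccccc1)(c1ccccc1)c1ccc(OC)cc1)C(=O)OC | intermediate
20 | seco thiol (19 with free SH at C10; not isolated) | ClCC[C@@H](O[Si](C)(C)C(C)(C)C)/C(C)=C\[C@@H](O)[C@H](C#C)[C@H](OCc1ccc(OC)cc1)[C@H](O[Si](CC)(CC)CC)C(S)C(=O)OC | intermediate
21 | eleven-membered cyclic sulfide: ring S–C1–C2–C3(OTBS)–C4(Me)=C5(Z)–C6(OH)–C7(ethynyl)–C8(OPMB)–C9(OTES)–C10(CO2Me); stereocentres as in 36, C10 epimers | [C@H]1(O[Si](C)(C)C(C)(C)C)/C(C)=C\[C@@H](O)[C@H](C#C)[C@H](OCc2ccc(OC)cc2)[C@H](O[Si](CC)(CC)CC)C(C(=O)OC)SCC1 | intermediate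
22 | eleven-membered cyclic sulfone (S,S-dioxide of 21) | [C@H]1(O[Si](C)(C)C(C)(C)C)/C(C)=C\[C@@H](O)[C@H](C#C)[C@H](OCc2ccc(OC)cc2)[C@H](O[Si](CC)(CC)CC)C(C(=O)OC)S(=O)(=O)CC1 | intermediate
23 | 10-chloro sulfone (22 with Cl on C10; not isolated) | [C@H]1(O[Si](C)(C)C(C)(C)C)/C(C)=C\[C@@H](O)[C@H](C#C)[C@H](OCc2ccc(OC)cc2)[C@H](O[Si](CC)(CC)CC)C(Cl)(C(=O)OC)S(=O)(=O)CC1 | intermediate
24 | episulfone: thiirane 1,1-dioxide fused across C1–C10 of the ten-membered ring (not isolated) | [C@H]1(O[Si](C)(C)C(C)(C)C)/C(C)=C\[C@@H](O)[C@H](C#C)[C@H](OCc2ccc(OC)cc2)[C@H](O[Si](CC)(CC)CC)C3(C(=O)OC)C(C1)S3(=O)=O | intermediate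
25 | ten-membered (1(10)E,4Z)-diene: 3-OTBS, 6-OH, 7-ethynyl, 8-OPMB, 9-OTES, 10-CO2Me; stereocentres as in 36 | [C@H]1(O[Si](C)(C)C(C)(C)C)/C(C)=C\[C@@H](O)[C@H](C#C)[C@H](OCc2ccc(OC)cc2)[C@H](O[Si](CC)(CC)CC)/C(C(=O)OC)=C\C1 | intermediate
26 | 6,12-lactone (trans-fused α-methylene-γ-butyrolactone): 3-OTBS, 8-OPMB, 9-OTES | [C@H]1(O[Si](C)(C)C(C)(C)C)/C(C)=C\[C@H]2OC(=O)C(=C)[C@@H]2[C@H](OCc3ccc(OC)cc3)[C@H](O[Si](CC)(CC)CC)/C(C(=O)OC)=C\C1 | intermediate
27 | C8 alcohol: 26 without the PMB group | [C@H]1(O[Si](C)(C)C(C)(C)C)/C(C)=C\[C@H]2OC(=O)C(=C)[C@@H]2[C@H](O)[C@H](O[Si](CC)(CC)CC)/C(C(=O)OC)=C\C1 | intermediate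
28 | methyl angelate [methyl (Z)-2-methylbut-2-enoate] | C/C=C(/C)C(=O)OC | starting material
29 | (Z)-2-methylbut-2-en-1-ol | C/C=C(/C)CO | intermediate
30 | [(2R,3S)-2,3-dimethyloxiran-2-yl]methanol | OC[C@@]1(C)O[C@H]1C | intermediate
31 | (2S,3S)-2,3-dimethyloxirane-2-carboxylic acid (epoxyangelic acid) | OC(=O)[C@@]1(C)O[C@H]1C | intermediate
32 | 8-O-[(2S,3S)-2,3-epoxy-2-methylbutanoyl] lactone: 3-OTBS, 9-OTES | [C@H]1(O[Si](C)(C)C(C)(C)C)/C(C)=C\[C@H]2OC(=O)C(=C)[C@@H]2[C@H](OC(=O)[C@@]3(C)O[C@H]3C)[C@H](O[Si](CC)(CC)CC)/C(C(=O)OC)=C\C1 | intermediate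
33 | C9 alcohol: 32 without the triethylsilyl group | [C@H]1(O[Si](C)(C)C(C)(C)C)/C(C)=C\[C@H]2OC(=O)C(=C)[C@@H]2[C@H](OC(=O)[C@@]3(C)O[C@H]3C)[C@H](O)/C(C(=O)OC)=C\C1 | intermediate
34 | 9-acetate: 3-OTBS | [C@H]1(O[Si](C)(C)C(C)(C)C)/C(C)=C\[C@H]2OC(=O)C(=C)[C@@H]2[C@H](OC(=O)[C@@]3(C)O[C@H]3C)[C@H](OC(C)=O)/C(C(=O)OC)=C\C1 | intermediate
35 | C3 alcohol: 4,5-deoxy (4Z-alkene) precursor of 36 | [C@H]1(O)/C(C)=C\[C@H]2OC(=O)C(=C)[C@@H]2[C@H](OC(=O)[C@@]3(C)O[C@H]3C)[C@H](OC(C)=O)/C(C(=O)OC)=C\C1 | intermediate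
36 | CNP0301544.1 | C=C1C(=O)O[C@H]2[C@H]1[C@H](OC(=O)[C@@]1(C)O[C@H]1C)[C@H](OC(C)=O)/C(C(=O)OC)=C\C[C@@H](O)[C@]1(C)O[C@H]21 | target

Total step count: 25.
Longest linear sequence: 17 steps (steps 1–6, 12–17, 21–25, from but-2-yn-1-ol).

Steps most likely to fail

Step 15. The C10 carbanion made for the chlorination may expel the C9 silyloxy group (E1cB) before it is chlorinated, or the chlorine may be handed back to the base before the episulfone closes. The fallback sets out from sulfide 21 and returns at chloro sulfone 23. Sulfide 21 is oxidised only to the cyclic sulfoxide F1 (NaIO4, MeOH–H2O, 0 °C). F1 is chlorinated α to sulfur on the ester side with NCS and pyridine in CH2Cl2, a sulfoxide α-chlorination that needs no carbanion, to give the 10-chloro sulfoxide F2. Buffered Oxone then gives 23, which is isolated and treated with KOt-Bu as in step 15 to reach 25.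

Step 16. Under the Lewis acidic Pd/Sn system the triethylsilyl or PMB ether may be lost, the allylic C6 alcohol may ionise, or the hydrocarbonylation of the hindered alkyne may stall. The fallback sets out from 25 and returns at 26. Molybdenum-catalysed hydrostannation (Mo(CO)3(CNt-Bu)3, Bu3SnH, THF, 55 °C) places tin on the internal alkyne carbon and gives the vinylstannane F3. Iododestannylation (I2, CH2Cl2, 0 °C) gives the 2-iodoalkene F4. Carbonylative lactonisation onto C6–OH (Pd(PPh3)4, CO 1 atm, Et3N, MeCN, 50 °C) then gives 26.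

Step 8. Proline may add to the ynal in a conjugate sense, or 12 may self-condense faster than it cross-couples. The fallback sets out from 13 (with commercial [(4-methoxybenzyl)oxy]acetic acid) and returns at 14. The acid is converted with ethanethiol (DCC, DMAP) into the S-ethyl thioester F5. LiHMDS and TMSCl give the (Z)-ketene silyl thioacetal F6. A tin(II) triflate/chiral diamine mediated anti-selective Mukaiyama aldol with 13 (the diamine enantiomer that delivers the 2S,3S adduct) gives the anti aldol thioester F7. DIBAL-H at −78 °C reduces F7 to aldehyde 14.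

Further compounds
F1 | step 15 | cyclic sulfoxide (S-oxide of 21; S epimers) | [C@H]1(O[Si](C)(C)C(C)(C)C)/C(C)=C\[C@@H](O)[C@H](C#C)[C@H](OCc2ccc(OC)cc2)[C@H](O[Si](CC)(CC)CC)C(C(=O)OC)S(=O)CC1
F2 | step 15 | 10-chloro sulfoxide | [C@H]1(O[Si](C)(C)C(C)(C)C)/C(C)=C\[C@@H](O)[C@H](C#C)[C@H](OCc2ccc(OC)cc2)[C@H](O[Si](CC)(CC)CC)C(Cl)(C(=O)OC)S(=O)CC1
F3 | step 16 | vinylstannane: 25 with 1-(tributylstannyl)vinyl in place of ethynyl at C7 | [C@H]1(O[Si](C)(C)C(C)(C)C)/C(C)=C\[C@@H](O)[C@H](C(=C)[Sn](CCCC)(CCCC)CCCC)[C@H](OCc2ccc(OC)cc2)[C@H](O[Si](CC)(CC)CC)/C(C(=O)OC)=C\C1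
F4 | step 16 | 2-iodoalkene: 25 with 1-iodovinyl in place of ethynyl at C7 | [C@H]1(O[Si](C)(C)C(C)(C)C)/C(C)=C\[C@@H](O)[C@H](C(I)=C)[C@H](OCc2ccc(OC)cc2)[C@H](O[Si](CC)(CC)CC)/C(C(=O)OC)=C\C1
F5 | step 8 | S-ethyl [(4-methoxybenzyl)oxy]ethanethioate | CCSC(=O)COCc1ccc(OC)cc1
F6 | step 8 | (Z)-1-(ethylsulfanyl)-2-[(4-methoxybenzyl)oxy]-1-(trimethylsilyloxy)ethene | CCS/C(O[Si](C)(C)C)=C\OCc1ccc(OC)cc1
F7 | step 8 | S-ethyl (2S,3S)-3-hydroxy-2-[(4-methoxybenzyl)oxy]-5-(trimethylsilyl)pent-4-ynethioate | CCSC(=O)[C@@H](OCc1ccc(OC)cc1)[C@@H](O)C#C[Si](C)(C)C
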